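The target is read as epioritin-(4β→6)-epioritin-(4β→6)-epioritin-4α-ol: three (2R,3R)-2,3-cis-7,8,4'-trihydroxyflavan units, the two upper ones 3,4-trans, the lowest one a 3,4-cis diol.

**Strategy.** The trimer is three copies of one 2R,3R flavan joined C4→C6, so one annulation serves every unit. Each heterocycle (ring C: O1, C2, C3, C4, C4a, C8a) is disconnected into the phenolic O1–C8a–C4a edge of a pyrogallol ring A and a C2–C3–C4 unit electrophilic at both ends: a cis-epoxy aldehyde. In one flask a titanium phenoxide adds its ortho carbon (C4a) to the aldehyde carbon (C4), then O1 opens the epoxide at benzylic C2 with inversion, giving the all-cis flavan-3,4-diol. Its C4 hydroxyl is then the handle for both interflavan bonds. The precursors are a monophenol and a three-carbon epoxide, not a flavan.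

Key step: step 7

Remark: compounds 1, 4 and 6 are taken as commercial; flavan numbering (O1, C2, C3, C4, C4a, C5–C8, C8a; ring A benzo, ring B the 2-aryl group, ring C the pyran) is used throughout, and α denotes the face that carries the C2 aryl group.

Step 1
Reactants: 1 2,3-bis(benzyloxy)benzaldehyde
Product: 3 2,3-bis(benzyloxy)phenol, via aryl formate 2 (not isolated)
Conditions: mCPBA, CH2Cl2, 0 °C to rt; then K2CO3 (cat.), MeOH, rt
Reagents that add atoms: meta-chloroperoxybenzoic acid, O=C(OO)c1cccc(Cl)c1
Why: Baeyer–Villiger (Dakin-type) oxidation in which the electron-rich ortho-alkoxyaryl group migrates to give the aryl formate, which is methanolysed in the same flask; no stereocentre is involved.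

Step 2
Reactants: 4 4-iodophenol
Product: 5 4-iodophenyl pivalate
Conditions: pivaloyl chloride, Et3N, DMAP (cat.), CH2Cl2, 0 °C
Reagents that add atoms: pivaloyl chloride, CC(C)(C)C(=O)Cl
Why: O-acylation of the phenol; the hindered electron-poor ester later tempers benzylic ionisation at C2, keeps ring B out of Friedel–Crafts reactions, and falls off in the final methanolysis.

Step 3
Reactants: 5 4-iodophenyl pivalate, 6 prop-2-yn-1-ol
Product: 7 3-[4-(pivaloyloxy)phenyl]prop-2-yn-1-ol
Conditions: PdCl2(PPh3)2 (cat.), CuI (cat.), Et3N, THF, rt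
Reagents that add atoms: none
Why: Sonogashira coupling of an aryl iodide with a terminal alkyne under mild amine conditions that leave the pivalate intact.

Step 4
Reactants: 7 3-[4-(pivaloyloxy)phenyl]prop-2-yn-1-ol
Product: 8 (Z)-3-[4-(pivaloyloxy)phenyl]prop-2-en-1-ol
Conditions: H2 (1 atm), Lindlar catalyst (Pd on CaCO3 poisoned with Pb(OAc)2), quinoline, EtOAc, rt
Reagents that add atoms: none
Why: Lindlar semihydrogenation adds H2 syn and should stop at the Z alkene.

Step 5
Reactants: 8 (Z)-3-[4-(pivaloyloxy)phenyl]prop-2-en-1-ol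
Product: 9 [(2R,3S)-3-[4-(pivaloyloxy)phenyl]oxiran-2-yl]methanol (cis-epoxide)
Conditions: Ti(OiPr)4 (cat.), D-(−)-diethyl tartrate (cat.), t-BuOOH, 4 Å molecular sieves, CH2Cl2, −20 °C
Reagents that add atoms: tert-butyl hydroperoxide, CC(C)(C)OO
Why: Sharpless asymmetric epoxidation, in which the D-tartrate titanium complex should deliver oxygen to the face that makes C2 R while the Z geometry is carried stereospecifically into the cis-epoxide (C3 S).

Step 6
Reactants: 9 [(2R,3S)-3-[4-(pivaloyloxy)phenyl]oxiran-2-yl]methanol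
Product: 10 (2S,3S)-3-[4-(pivaloyloxy)phenyl]oxirane-2-carbaldehyde (cis)
Conditions: Dess–Martin periodinane, pyridine, CH2Cl2, 0 °C
Reagents that add atoms: none
Why: Dess–Martin oxidation under buffered non-basic conditions should give the epoxy aldehyde without epoxide opening or epimerisation (the descriptor at C2 changes only through priorities).

Step 7
Reactants: 3 2,3-bis(benzyloxy)phenol, 10 (2S,3S)-3-[4-(pivaloyloxy)phenyl]oxirane-2-carbaldehyde
Product: 13 (2R,3R,4R)-7,8-bis(benzyloxy)-2-[4-(pivaloyloxy)phenyl]chromane-3,4-diol, via titanium phenoxide 11 (not isolated), via epoxy carbinol 12 (not isolated)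
Conditions: 3, Ti(OiPr)4 (1.0 equiv), toluene, rt, i-PrOH removed in vacuo; then 10 (1.0 equiv), CH2Cl2, −20 °C to rt, then 40 °C; aqueous work-up
Reagents that add atoms: none
Why: Proposed new method: the triisopropoxytitanium phenoxide 11 should add its free ortho carbon (future C4a) to the aldehyde carbon (C4) through a closed six-membered transition state in which titanium bridges the phenoxide and carbonyl oxygens, and the titanium alkoxide of the resulting 2,3-epoxy alcohol 12 should then activate the epoxide oxygen so that the phenolic oxygen (O1) opens the benzylic carbon (C2). The closest known reaction types are the ortho-specific hydroxyalkylation of titanium and magnesium phenoxides with α-oxygenated aldehydes, the titanium-mediated opening of 2,3-epoxy alcohols at the carbon remote from the carbinol, and the 6-endo cyclisation of epoxy phenols to flavan-3-ols; their union in one flask on an epoxy aldehyde is the untested part. Ring C closes by a 6-endo-tet epoxide opening, preferred over 5-exo attack at C3 because C2 is benzylic and is the carbon to which the titanium chelate of the C4 alkoxide directs a nucleophile. C3 keeps the epoxide C–O bond set in step 5, C2 is formed by SN2 inversion of the cis-epoxide (hence 2,3-cis, 2R), and C4 is set by polar Felkin–Anh addition anti to the epoxide C–O bond, which a non-chelating titanium phenoxide should favour, giving the 3,4-cis (4R) carbinol. The step needs ortho rather than para C-alkylation (secured by the metal phenoxide template), mono- rather than bis-arylation (equimolar partners, low temperature) and clean inversion at C2 (the electron-poor pivaloyloxyphenyl group disfavours a benzylic cation). The C4 configuration is needed only in the unit that becomes the lower flavan-3,4-diol; in the other two it is erased at the coupling stage.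

Step 8
Reactants: 13 (2R,3R,4R)-7,8-bis(benzyloxy)-2-[4-(pivaloyloxy)phenyl]chromane-3,4-diol
Product: 14 3,4-O-carbonyl derivative of 13 (cis-fused cyclic carbonate; lower-unit building block)
Conditions: 1,1'-carbonyldiimidazole, CH2Cl2, rt
Reagents that add atoms: 1,1'-carbonyldiimidazole, O=C(n1ccnc1)n1ccnc1
Why: Carbonylation of the cis-3,4-diol closes the five-membered cyclic carbonate, which removes both hydroxyls as competing nucleophiles and ties the benzylic C4–O bond into a ring so that it should not ionise in step 11; no stereocentre changes.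

Step 9
Reactants: 13 (2R,3R,4R)-7,8-bis(benzyloxy)-2-[4-(pivaloyloxy)phenyl]chromane-3,4-diol
Product: 15 3,4-di-O-acetyl derivative of 13
Conditions: Ac2O, pyridine, DMAP (cat.), CH2Cl2, rt
Reagents that add atoms: acetic anhydride, CC(=O)OC(C)=O
Why: Esterification of both hydroxyls makes the 4-acetate a leaving group and the 3-acetate a neighbouring group for the coupling; configuration is retained.

Step 10
Reactants: 15 3,4-di-O-acetyl derivative of 13
Product: 16 6-bromo derivative of 15
Conditions: N-bromosuccinimide, CH2Cl2, 0 °C, dark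
Reagents that add atoms: N-bromosuccinimide, O=C1CCC(=O)N1Br
Why: Electrophilic aromatic bromination should go to C6 of ring A, the only free position para to O1 and ortho to the 7-benzyloxy group (ring B is deactivated by the pivalate), and the bromine caps the one nucleophilic carbon of the future upper unit.

Step 11
Reactants: 15 3,4-di-O-acetyl derivative of 13, 14 3,4-O-carbonyl derivative of 13
Product: 17 protected dimer, 3-O-acetyl-7,8-di-O-benzyl-4'-O-pivaloylepioritin-(4β→6)-[7,8-di-O-benzyl-4'-O-pivaloylepioritin-4α-ol 3,4-O-carbonate]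
Conditions: 14 (3 equiv), TMSOTf (0.2 equiv), 4 Å molecular sieves, CH2Cl2, −78 to −40 °C, slow addition of 15; excess 14 recovered
Reagents that add atoms: none
Why: Lewis-acid ionisation of the benzylic 4-acetate gives the flavan-4-yl cation (stabilised by O1 and the 7-benzyloxy group), which C6 of 14 should capture in a Friedel–Crafts alkylation of the kind used for interflavan bonds; the 3α-acetoxy group covers the α face, so the new C4 stereocentre is 4β (3,4-trans), and the excess of 14 suppresses self-alkylation of 15.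

Step 12
Reactants: 16 6-bromo derivative of 15, 17 protected dimer
Product: 18 protected trimer, 6-bromo-3-O-acetyl-7,8-di-O-benzyl-4'-O-pivaloylepioritin-(4β→6)-3-O-acetyl-7,8-di-O-benzyl-4'-O-pivaloylepioritin-(4β→6)-[7,8-di-O-benzyl-4'-O-pivaloylepioritin-4α-ol 3,4-O-carbonate]
Conditions: 16 (1.1 equiv), TMSOTf (0.2 equiv), 4 Å molecular sieves, CH2Cl2, −78 to −30 °C
Reagents that add atoms: none
Why: The same Friedel–Crafts interflavan coupling, here equimolar because the bromine cap prevents self-alkylation of 16 and the only nucleophilic carbon left is C6 of the upper unit of 17 (C6 of the lower unit is substituted, the C5 positions are peri-hindered, ring B is deactivated); attack trans to the 3-acetoxy group again sets 4β.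

Step 13
Reactants: 18 protected trimer
Product: 19 6-bromo-7,8-di-O-benzylepioritin-(4β→6)-7,8-di-O-benzylepioritin-(4β→6)-7,8-di-O-benzylepioritin-4α-ol
Conditions: K2CO3 (cat.), MeOH/THF, 40 °C, argon
Reagents that add atoms: none
Why: Zemplén-type transesterification should remove two acetates, three aryl pivalates and the cyclic carbonate by acyl–oxygen cleavage, so no stereocentre is touched while the oxidation-prone ring A oxygens stay benzylated.

Step 14
Reactants: 19 6-bromo-7,8-di-O-benzylepioritin-(4β→6)-7,8-di-O-benzylepioritin-(4β→6)-7,8-di-O-benzylepioritin-4α-ol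
Product: 20 epioritin-(4β→6)-epioritin-(4β→6)-epioritin-4α-ol (target)
Conditions: H2 (1 atm), Pd(OH)2 on carbon, Et3N (1.1 equiv), THF/MeOH, rt; filtration under argon
Reagents that add atoms: none
Why: Catalytic hydrogenolysis should cleave the six benzyl ethers and the aryl C–Br bond in one operation, the amine buffering HBr so that the benzylic C4 hydroxyl of the lower unit is neither ionised nor reduced.

**Compound list**

1 | 2,3-bis(benzyloxy)benzaldehyde | O=Cc1cccc(OCc2ccccc2)c1OCc1ccccc1 | starting material
2 | 2,3-bis(benzyloxy)phenyl formate | O=COc1cccc(OCc2ccccc2)c1OCc1ccccc1 | intermediate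
3 | 2,3-bis(benzyloxy)phenol | Oc1cccc(OCc2ccccc2)c1OCc1ccccc1 | intermediate
4 | 4-iodophenol | Oc1ccc(I)cc1 | starting material
5 | 4-iodophenyl pivalate | CC(C)(C)C(=O)Oc1ccc(I)cc1 | intermediate
6 | prop-2-yn-1-ol | C#CCO | starting material
7 | 3-[4-(pivaloyloxy)phenyl]prop-2-yn-1-ol | OCC#Cc1ccc(OC(=O)C(C)(C)C)cc1 | intermediate
8 | (Z)-3-[4-(pivaloyloxy)phenyl]prop-2-en-1-ol | OC/C=C\c1ccc(OC(=O)C(C)(C)C)cc1 | intermediate
9 | [(2R,3S)-3-[4-(pivaloyloxy)phenyl]oxiran-2-yl]methanol (cis) | OC[C@H]1O[C@H]1c1ccc(OC(=O)C(C)(C)C)cc1 | intermediate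
10 | (2S,3S)-3-[4-(pivaloyloxy)phenyl]oxirane-2-carbaldehyde (cis) | O=C[C@H]1O[C@H]1c1ccc(OC(=O)C(C)(C)C)cc1 | intermediate
11 | triisopropoxytitanium 2,3-bis(benzyloxy)phenoxide | CC(C)O[Ti](OC(C)C)(OC(C)C)Oc1cccc(OCc2ccccc2)c1OCc1ccccc1 | intermediate
12 | (R)-[3,4-bis(benzyloxy)-2-hydroxyphenyl]{(2R,3S)-3-[4-(pivaloyloxy)phenyl]oxiran-2-yl}methanol (titanium-bound in the flask, drawn metal-free) | Oc1c(OCc2ccccc2)c(OCc2ccccc2)ccc1[C@@H](O)[C@H]1O[C@H]1c1ccc(OC(=O)C(C)(C)C)cc1 | intermediate
13 | (2R,3R,4R)-7,8-bis(benzyloxy)-2-[4-(pivaloyloxy)phenyl]chromane-3,4-diol (2,3-cis-3,4-cis) | c1cc2c(c(OCc3ccccc3)c1OCc1ccccc1)O[C@H](c1ccc(OC(=O)C(C)(C)C)cc1)[C@H](O)[C@@H]2O | intermediate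
14 | 3,4-O-carbonyl derivative of 13 (cis-fused cyclic carbonate) | c1cc2c(c(OCc3ccccc3)c1OCc1ccccc1)O[C@H](c1ccc(OC(=O)C(C)(C)C)cc1)[C@H](OC(=O)O3)[C@@H]23 | intermediate
15 | 3,4-di-O-acetyl derivative of 13 | c1cc2c(c(OCc3ccccc3)c1OCc1ccccc1)O[C@H](c1ccc(OC(=O)C(C)(C)C)cc1)[C@H](OC(C)=O)[C@@H]2OC(C)=O | intermediate
16 | 6-bromo-3,4-di-O-acetyl derivative of 13 | Brc1cc2c(c(OCc3ccccc3)c1OCc1ccccc1)O[C@H](c1ccc(OC(=O)C(C)(C)C)cc1)[C@H](OC(C)=O)[C@@H]2OC(C)=O | intermediate
17 | protected dimer: upper unit 3-O-acetyl, 4β-linked to C6 of the carbonate-protected lower unit | c1cc2c(c(OCc3ccccc3)c1OCc1ccccc1)O[C@H](c1ccc(OC(=O)C(C)(C)C)cc1)[C@H](OC(C)=O)[C@H]2c1cc2c(c(OCc3ccccc3)c1OCc1ccccc1)O[C@H](c1ccc(OC(=O)C(C)(C)C)cc1)[C@H](OC(=O)O3)[C@@H]23 | intermediate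
18 | protected trimer: 6-bromo upper unit and middle unit both 3-O-acetyl and 4β→6 linked, lower unit 3,4-O-carbonate | Brc1cc2c(c(OCc3ccccc3)c1OCc1ccccc1)O[C@H](c1ccc(OC(=O)C(C)(C)C)cc1)[C@H](OC(C)=O)[C@H]2c1cc2c(c(OCc3ccccc3)c1OCc1ccccc1)O[C@H](c1ccc(OC(=O)C(C)(C)C)cc1)[C@H](OC(C)=O)[C@H]2c1cc2c(c(OCc3ccccc3)c1OCc1ccccc1)O[C@H](c1ccc(OC(=O)C(C)(C)C)cc1)[C@H](OC(=O)O3)[C@@H]23 | intermediate
19 | 6-bromo-hexa-O-benzyl trimer with free 3-, 4- and 4'-hydroxyls | Brc1cc2c(c(OCc3ccccc3)c1OCc1ccccc1)O[C@H](c1ccc(O)cc1)[C@H](O)[C@H]2c1cc2c(c(OCc3ccccc3)c1OCc1ccccc1)O[C@H](c1ccc(O)cc1)[C@H](O)[C@H]2c1cc2c(c(OCc3ccccc3)c1OCc1ccccc1)O[C@H](c1ccc(O)cc1)[C@H](O)[C@@H]2O | intermediate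
20 | epioritin-(4β→6)-epioritin-(4β→6)-epioritin-4α-ol | Oc1ccc([C@H]2Oc3c(ccc(O)c3O)[C@H](c3cc4c(c(O)c3O)O[C@H](c3ccc(O)cc3)[C@H](O)[C@H]4c3cc4c(c(O)c3O)O[C@H](c3ccc(O)cc3)[C@H](O)[C@@H]4O)[C@H]2O)cc1 | target

**Step count and risks**

Total step count: 14. Longest linear sequence: 11 steps (2, 3, 4, 5, 6, 7, 9, 10, 12, 13, 14).

Steps most likely to fail:

1. Step 7 (proposed new method). What may go wrong: the titanium-bound epoxy carbinol may ionise at C4 to an ortho-quinone methide and be arylated a second time, or the epoxide may open with isopropoxide or lose stereochemical integrity before ring C closes. Fallback with known reactions, reversing the order of the two bond formations: it sets out from epoxy alcohol 9 and phenol 3. Titanium-mediated opening of 9 by 3 at the benzylic carbon remote from the carbinol (Ti(OiPr)4, toluene, 50 °C, inversion) should give the 3-aryloxy-1,2-diol F1. Oxidation of the primary alcohol only (TEMPO cat., PhI(OAc)2, CH2Cl2) should give the α-hydroxy aldehyde F2. Intramolecular Friedel–Crafts hydroxyalkylation (MgBr2·OEt2 or SnCl4, CH2Cl2, −78 °C) then closes C4a–C4; chelation of the aldehyde with the axial C3 hydroxyl is possible only in the arrangement that leads to the 3,4-cis diol, and the route is rejoined at 13.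

2. Step 11. What may go wrong: self-alkylation of 15 at its own C6 and ionisation of the carbonate-bound C4 of 14 under the hard Lewis acid, giving oligomer mixtures. Fallback by orthogonal soft activation: it sets out from 15, which with 4-methylbenzenethiol and BF3·OEt2 (cat.) in CH2Cl2 at −40 °C should give the 4β-arylsulfanyl 3-acetate F3. AgBF4 in THF at 0 °C then ionises only the C–S bond while F3 is added slowly to excess 14, whose C–O bonds are inert to the thiophile, and the route is rejoined at 17.

3. Step 12. What may go wrong: slow capture of the cation from 16 by the hindered C6 of the dimer, so that elimination or acyl loss from the cation precursor takes over. Fallback by reversed order of assembly, so that both C–C bonds are made with a monomeric nucleophile: it sets out from 16 and the 4β-arylsulfanyl 3-acetate F3 (made from 15 as above). TMSOTf (cat.) at −78 °C should ionise only the acetate of 16, the C–S bond of F3 being inert to the hard silyl Lewis acid as a thioglycoside is, and should give the bromo-capped dimer thioether F4. AgBF4 in THF with 14 then forms the second interflavan bond, and the route is rejoined at 18.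

Further compounds
F1 | step 7 | 3-aryloxy-1,2-diol: (2R)-configured carbinol bearing at C3 the 2,3-bis(benzyloxy)phenoxy group and the 4-(pivaloyloxy)phenyl group (C3 inverted relative to 9) | OC[C@@H](O)[C@H](Oc1cccc(OCc2ccccc2)c1OCc1ccccc1)c1ccc(OC(=O)C(C)(C)C)cc1
F2 | step 7 | α-hydroxy aldehyde from F1 (primary alcohol oxidised) | O=C[C@@H](O)[C@H](Oc1cccc(OCc2ccccc2)c1OCc1ccccc1)c1ccc(OC(=O)C(C)(C)C)cc1
F3 | step 11 | 4β-(4-methylphenylsulfanyl) 3-O-acetyl derivative of 13 | c1cc2c(c(OCc3ccccc3)c1OCc1ccccc1)O[C@H](c1ccc(OC(=O)C(C)(C)C)cc1)[C@H](OC(C)=O)[C@H]2Sc1ccc(C)cc1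
F4 | step 12 | bromo-capped dimer thioether: 6-bromo-3-O-acetyl upper unit 4β→6 linked to a 3-O-acetyl unit carrying 4β-(4-methylphenylsulfanyl) | Brc1cc2c(c(OCc3ccccc3)c1OCc1ccccc1)O[C@H](c1ccc(OC(=O)C(C)(C)C)cc1)[C@H](OC(C)=O)[C@H]2c1cc2c(c(OCc3ccccc3)c1OCc1ccccc1)O[C@H](c1ccc(OC(=O)C(C)(C)C)cc1)[C@H](OC(C)=O)[C@H]2Sc1ccc(C)cc1
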